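Single product at 30 min is two fractions multiplied: the substrate gone, and the keep, meaning the share of that gone substrate still standing as single product (a selectivity).

| setting | dawn | autumn | delta | gamma | beta |
|---|---|---|---|---|---|
| substrate | 0.050 M | 0.050 M | 0.050 M | 0.050 M | 0.050 M |
| coupling partner | 0.037 M | 0.095 M | 0.0250 M | 0.0500 M | 0.0750 M |
| capture agent | 0.050 M | 0.050 M | 0.0500 M | 0.0500 M | 0.0500 M |
| remark | run made earlier | run made earlier |  |  |  |
| time |  |  | 30 min | 30 min | 30 min |

| run | time / min | single product / % | double product / % | substrate / % |
|---|---|---|---|---|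
| dawn | 8.00 | 8.8 | 0 | 90.3 |
| dawn | 15.0 | 13.7 | 0.5 | 85.2 |
| dawn | 25.0 | 19.0 | 1.6 | 77.4 |
| dawn | 30.0 | 21.1 | 0.2 | 74.6 |
| autumn | 8.00 | 18.0 | 0.4 | 79.3 |
| autumn | 15.0 | 29.3 | 2.5 | 66.8 |
| autumn | 25.0 | 38.3 | 5.7 | 54.1 |
| autumn | 30.0 | 38.9 | 6.7 | 47.6 |

(scatter of a reading: 1 percentage point)

- what was read earlier has a scatter of 1 percentage point, one standard deviation

- final single product, as a percentage of the substrate charged, for each flask in turn (delta, gamma, beta)

Treat the substrate loss as pseudo-first-order. The fraction left at 30 min is then exp(−E·r), where r is the partner charge over the substrate charge and E is read from a run.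

Which numbers must you know well? Take gamma. One scatter in dawn's last substrate reading moves dawn's E by 0.0181, and gamma's single product by 0.98 percentage points if you read E from dawn by itself. One scatter in dawn's last single product reading moves dawn's keep by 0.0394, and gamma's single product by about as much. So both matter. The double product readings do not enter this reckoning. The capture agent has the same charge in every flask, so its effect sits inside the keep.

Now the numbers. Dawn reads E = 0.396 and autumn 0.391, so I take 0.393. The keep reads 0.831 in dawn and 0.742 in autumn. Interpolating on the partner charge, gamma's keep is 0.811 and beta's 0.773. Delta's partner charge lies below dawn's, so delta's 0.849 is an extrapolation along the same line. My single product is 15.2 %, 26.4 % and 34.4 %.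

The forecast gives 15.5 %, 27.5 % and 35.5 %, each above mine , with the words “I therefore shade the values down”.

The flasks give 14.5 %, 25.7 % and 34.1 %.

    coupling partner + single product ⇌ double product (K = 10.0 L mol⁻¹, k = 0.00210 L mol⁻¹ s⁻¹)
    substrate + coupling partner → single product (k = 0.00530 L mol⁻¹ s⁻¹)
    single product + capture agent → trapped intermediate (k = 0.00320 L mol⁻¹ s⁻¹)

Gamma's keep comes out at 0.802 and beta's at 0.770, against my 0.811 and 0.773. In delta at 12.6 min, the capture agent takes single product 3.7 times as fast as the forward step to double product does. At 30.0 min, delta still makes single product 2.66 times faster than it uses it up, and its keep stands at 0.832, against my extrapolated 0.849.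

(The readings are calculated with made-up constants; the scatter is artificial.)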